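**Plan**

- Numbering: ring A is the 1,3,5-trisubstituted ring (C1 oxygenated, C3 chain, C5 ether oxygen). Ring B has C1 on the ether oxygen, oxygens at C2 and C6, and the chain at C4. The chain runs from C1' on ring B C4 to C12' on ring A C3.
- Retrosynthesis: the three phenols become methyl ethers and a carbonyl is placed at benzylic C1'. The 20-membered ring is then cut at C3'–C4'.
- Enabling feature: ring B C4 lies para to the ether oxygen on C1 and carries C1'. A carbonyl there makes C1'–C3' an aryl vinyl ketone acceptor for a C4' radical, and because it is benzylic it can be removed afterwards.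
- Further cuts: C1'–C2' (vinyl Grignard on the formyl group of syringaldehyde), the ring A C5–O bond (Ullmann etherification), and the ring A C3–C12' bond (B-alkyl Suzuki coupling).
- Forward order: chain onto ring A, ring B attached through oxygen, vinyl carbinol, acid, redox-active ester, oxidation to the enone, closure of the single macrocycle, then deoxygenation at C1' and demethylation.
- Stereochemistry: the target has no stereocentre. The carbinol carbon C1' is racemic whenever it exists and is removed by oxidation or by reduction to CH2.

Key step: step 7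

Remark: the enone is unveiled only in the last step before ring closure, by neutral oxidation of a vinyl carbinol, because amine- or base-mediated methylenation of an acetyl group would endanger the N-acyloxyphthalimide.

**Route**

Step 1
Reactants: 1 methyl dec-9-enoate; 2 3,5-dibromoanisole (1,3-dibromo-5-methoxybenzene)
Product: 4 methyl 10-(3-bromo-5-methoxyphenyl)decanoate, via B-alkyl-9-BBN adduct 3 (not isolated)
Conditions: 9-BBN, THF, 0 °C to rt; then 2 (3 equiv), Pd(dppf)Cl2 (5 mol%), aq. K3PO4, DMF, 60 °C
Reagents that add atoms: none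
Why: B-alkyl Suzuki–Miyaura coupling, in which anti-Markovnikov hydroboration of the terminal alkene by 9-BBN spares the ester, and the threefold excess of the symmetric dibromide (recoverable) should hold the reaction at a single coupling.

Step 2
Reactants: 4 methyl 10-(3-bromo-5-methoxyphenyl)decanoate; 5 syringaldehyde (4-hydroxy-3,5-dimethoxybenzaldehyde)
Product: 6 methyl 10-[3-(4-formyl-2,6-dimethoxyphenoxy)-5-methoxyphenyl]decanoate
Conditions: CuI (10 mol%), picolinic acid (20 mol%), K3PO4, DMSO, 90 °C
Reagents that add atoms: none
Why: Ullmann-type copper-catalysed O-arylation with the picolinic acid ligand, a system known to couple phenols bearing two ortho substituents with aryl bromides, while the aldehyde has no α-hydrogen and the methyl ester is inert to anhydrous phosphate.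

Step 3
Reactants: 6 methyl 10-[3-(4-formyl-2,6-dimethoxyphenoxy)-5-methoxyphenyl]decanoate
Product: 7 methyl 10-[3-[4-(1-hydroxyprop-2-en-1-yl)-2,6-dimethoxyphenoxy]-5-methoxyphenyl]decanoate (racemic)
Conditions: vinylMgBr (1.1 equiv), THF, −78 °C; then aq. NH4Cl
Reagents that add atoms: vinylmagnesium bromide, C=C[Mg]Br
Why: Grignard 1,2-addition, which at −78 °C should take the aldehyde far faster than the methyl ester, and the new carbinol centre is racemic and of no consequence because step 6 removes it.

Step 4
Reactants: 7 methyl 10-[3-[4-(1-hydroxyprop-2-en-1-yl)-2,6-dimethoxyphenoxy]-5-methoxyphenyl]decanoate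
Product: 8 10-[3-[4-(1-hydroxyprop-2-en-1-yl)-2,6-dimethoxyphenoxy]-5-methoxyphenyl]decanoic acid (racemic)
Conditions: LiOH, THF/MeOH/H2O, rt; then 1 M HCl to pH 4, 0 °C
Reagents that add atoms: lithium hydroxide, [Li+].[OH-]
Why: Saponification of the methyl ester, to which the allylic benzylic alcohol is stable, with a cold and only mildly acidic work-up to avoid allylic transposition of the carbinol.

Step 5
Reactants: 8 10-[3-[4-(1-hydroxyprop-2-en-1-yl)-2,6-dimethoxyphenoxy]-5-methoxyphenyl]decanoic acid
Product: 9 1,3-dioxoisoindolin-2-yl 10-[3-[4-(1-hydroxyprop-2-en-1-yl)-2,6-dimethoxyphenoxy]-5-methoxyphenyl]decanoate (racemic)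
Conditions: N-hydroxyphthalimide (1.1 equiv), DIC (1.1 equiv), DMAP (5 mol%), CH2Cl2, 0 °C to rt
Reagents that add atoms: N-hydroxyphthalimide, O=C1c2ccccc2C(=O)N1O
Why: Steglich-type carbodiimide esterification, in which the acidic N-hydroxyphthalimide (pKa near 6) should trap the O-acylisourea much faster than the hindered secondary alcohol, so the carbinol needs no protection.

Step 6
Reactants: 9 1,3-dioxoisoindolin-2-yl 10-[3-[4-(1-hydroxyprop-2-en-1-yl)-2,6-dimethoxyphenoxy]-5-methoxyphenyl]decanoate
Product: 10 1,3-dioxoisoindolin-2-yl 10-[3-(4-acryloyl-2,6-dimethoxyphenoxy)-5-methoxyphenyl]decanoate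
Conditions: Dess–Martin periodinane (1.2 equiv), CH2Cl2, 0 °C to rt; short silica pad, kept in dilute solution and used at once
Reagents that add atoms: none
Why: Dess–Martin oxidation of the secondary allylic benzylic alcohol under neutral, non-nucleophilic conditions should unveil the aryl vinyl ketone without touching the N-acyloxyphthalimide, and immediate use in dilute solution guards against polymerisation.

Step 7
Reactants: 10 1,3-dioxoisoindolin-2-yl 10-[3-(4-acryloyl-2,6-dimethoxyphenoxy)-5-methoxyphenyl]decanoate
Product: 11 1^5,3^2,3^6-trimethoxy-2-oxa-1(1,3),3(1,4)-dibenzenacyclopentadecaphan-4-one (20-membered macrocyclic aryl ketone, C=O at C1', tri-O-methyl ether)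
Conditions: Ru(bpy)3(PF6)2 (2 mol%), Hantzsch ester (1.5 equiv), i-Pr2NEt (2 equiv), degassed CH2Cl2, blue LEDs (450 nm), 25 °C; 10 added by syringe pump over 12 h, final 2 mM
Reagents that add atoms: none
Why: Proposed new method: the photoexcited ruthenium complex is reduced by i-Pr2NEt and the resulting [Ru(bpy)3]+ passes an electron to the phthalimide ester of 10, whose N–O bond breaks with loss of CO2 to leave a nucleophilic primary radical at C4'; this adds to the unsubstituted terminus C3' of the electron-poor aryl vinyl ketone, and the α-keto radical takes a hydrogen atom (or an electron and a proton) from the Hantzsch ester, which also returns the amine radical cation to the amine. The closest known reaction types are the intermolecular photoredox decarboxylative Giese addition of N-acyloxyphthalimides to enones and the tin hydride-mediated endo macrocyclisation of ω-iodoalkyl vinyl ketones, and their union in one ring-forming step is what is new. The single ring closes in the 20-endo-trig mode, the radical attacking the terminal CH2 so that C2' lies inside the ring. No stereocentre is formed. The step needs ring closure to outrun hydrogen transfer to the C4' radical and intermolecular addition, and the polarity-matched unhindered enone terminus, the slow addition that keeps the standing concentration of 10 well below the nominal 2 mM, and the modest hydrogen-donor ability of the dihydropyridine towards alkyl radicals should secure this.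

Step 8
Reactants: 11 1^5,3^2,3^6-trimethoxy-2-oxa-1(1,3),3(1,4)-dibenzenacyclopentadecaphan-4-one
Product: 13 1^5,3^2,3^6-trimethoxy-2-oxa-1(1,3),3(1,4)-dibenzenacyclopentadecaphane (macrocycle with CH2 at C1', tri-O-methyl ether), via macrocyclic benzylic alcohol 12 (not isolated)
Conditions: Et3SiH (5 equiv), CF3CO2H, CH2Cl2, rt to 40 °C
Reagents that add atoms: none
Why: Ionic hydrogenation, in which hydride transfer from the silane to the protonated aryl ketone gives the benzylic alcohol, which ionises to a benzylic cation assisted by the para aryloxy group and takes a second hydride to give CH2.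

Step 9
Reactants: 13 1^5,3^2,3^6-trimethoxy-2-oxa-1(1,3),3(1,4)-dibenzenacyclopentadecaphane
Product: 14 2-oxa-1(1,3),3(1,4)-dibenzenacyclopentadecaphane-1^5,3^2,3^6-triol (CNP0314249.0)
Conditions: BBr3 (6 equiv), CH2Cl2, −78 °C to rt; then H2O
Reagents that add atoms: none
Why: Lewis acid cleavage of aryl methyl ethers by BBr3, where bromide attacks each O-methyl carbon, should free the three phenols while the diaryl ether, which has no sp3 carbon on oxygen, stays intact.

**Compound list**

1 | methyl dec-9-enoate | C=CCCCCCCCC(=O)OC | starting material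
2 | 3,5-dibromoanisole (1,3-dibromo-5-methoxybenzene) | COc1cc(Br)cc(Br)c1 | starting material
3 | methyl 10-(9-borabicyclo[3.3.1]nonan-9-yl)decanoate (formed in situ) | COC(=O)CCCCCCCCCB1C2CCCC1CCC2 | intermediate
4 | methyl 10-(3-bromo-5-methoxyphenyl)decanoate | COC(=O)CCCCCCCCCc1cc(Br)cc(OC)c1 | intermediate
5 | syringaldehyde (4-hydroxy-3,5-dimethoxybenzaldehyde) | COc1cc(C=O)cc(OC)c1O | starting material
6 | methyl 10-[3-(4-formyl-2,6-dimethoxyphenoxy)-5-methoxyphenyl]decanoate | COC(=O)CCCCCCCCCc1cc(OC)cc(Oc2c(OC)cc(C=O)cc2OC)c1 | intermediate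
7 | methyl 10-[3-[4-(1-hydroxyprop-2-en-1-yl)-2,6-dimethoxyphenoxy]-5-methoxyphenyl]decanoate (racemic) | COC(=O)CCCCCCCCCc1cc(OC)cc(Oc2c(OC)cc(C(O)C=C)cc2OC)c1 | intermediate
8 | 10-[3-[4-(1-hydroxyprop-2-en-1-yl)-2,6-dimethoxyphenoxy]-5-methoxyphenyl]decanoic acid (racemic) | OC(=O)CCCCCCCCCc1cc(OC)cc(Oc2c(OC)cc(C(O)C=C)cc2OC)c1 | intermediate
9 | 1,3-dioxoisoindolin-2-yl 10-[3-[4-(1-hydroxyprop-2-en-1-yl)-2,6-dimethoxyphenoxy]-5-methoxyphenyl]decanoate (racemic) | O=C(CCCCCCCCCc1cc(OC)cc(Oc2c(OC)cc(C(O)C=C)cc2OC)c1)ON1C(=O)c2ccccc2C1=O | intermediate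
10 | 1,3-dioxoisoindolin-2-yl 10-[3-(4-acryloyl-2,6-dimethoxyphenoxy)-5-methoxyphenyl]decanoate | O=C(CCCCCCCCCc1cc(OC)cc(Oc2c(OC)cc(C(=O)C=C)cc2OC)c1)ON1C(=O)c2ccccc2C1=O | intermediate
11 | 1^5,3^2,3^6-trimethoxy-2-oxa-1(1,3),3(1,4)-dibenzenacyclopentadecaphan-4-one (macrocyclic ketone, C=O at C1') | COc1cc2cc(c1)Oc1c(OC)cc(cc1OC)C(=O)CCCCCCCCCCC2 | intermediate
12 | 1^5,3^2,3^6-trimethoxy-2-oxa-1(1,3),3(1,4)-dibenzenacyclopentadecaphan-4-ol (racemic, formed in situ) | COc1cc2cc(c1)Oc1c(OC)cc(cc1OC)C(O)CCCCCCCCCCC2 | intermediate
13 | 1^5,3^2,3^6-trimethoxy-2-oxa-1(1,3),3(1,4)-dibenzenacyclopentadecaphane | COc1cc2cc(c1)Oc1c(OC)cc(cc1OC)CCCCCCCCCCCC2 | intermediate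
14 | 2-oxa-1(1,3),3(1,4)-dibenzenacyclopentadecaphane-1^5,3^2,3^6-triol (CNP0314249.0) | Oc1cc2cc(c1)Oc1c(O)cc(cc1O)CCCCCCCCCCCC2 | target

**Count and risks**

Total step count: 9. Longest linear sequence: 9 steps, from methyl dec-9-enoate 1 to the target 14.

Steps most likely to fail:

Step 7 (bears the label). The C4' radical may be quenched by hydrogen transfer before it reaches C3'. It may instead add to the enone of a second molecule and start oligomerisation. The enone may also be reduced or polymerised under the reducing, irradiated conditions. The fallback uses known chemistry and sets out from 9. Triphenylphosphine-catalysed iododecarboxylation of the N-acyloxyphthalimide (LiI, PPh3 cat., acetone, blue LEDs, rt) would give the hydroxy iodide 1-[4-[3-(9-iodononyl)-5-methoxyphenoxy]-3,5-dimethoxyphenyl]prop-2-en-1-ol F1. Dess–Martin oxidation in CH2Cl2 would then give the iodo enone 1-[4-[3-(9-iodononyl)-5-methoxyphenoxy]-3,5-dimethoxyphenyl]prop-2-en-1-one F2. Slow addition of Bu3SnH with AIBN to F2 in refluxing benzene at about 3 mM is the established tin hydride macrocyclisation of ω-iodoalkyl vinyl ketones. It should close the same C3'–C4' bond and comes back to the route at 11.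

Step 2. The phenoxide of syringaldehyde is flanked by two methoxy groups and deactivated by the para formyl group, so its transfer to copper may be slow. Prolonged heating could then lead to reductive loss of bromine from 4 or to ester cleavage. The fallback sets out from 4 and changes the roles of the partners. Palladium-catalysed borylation (B2(OH)4, Pd(OAc)2, XPhos, KOAc, EtOH, 80 °C) would give [3-methoxy-5-(10-methoxy-10-oxodecyl)phenyl]boronic acid F3. Oxidative Chan–Lam coupling of F3 with 5 (Cu(OAc)2 20 mol%, pyridine, 4 Å molecular sieves, CH2Cl2, O2, rt) is a reaction type known to tolerate phenols with two ortho substituents. It comes back to the route at 6.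

Step 8. The para aryloxy group is twisted out of conjugation by its two ortho methoxy neighbours and the meta methoxy groups withdraw inductively. Ionisation of the intermediate alcohol 12 may therefore be slow, and the reduction could stall at the carbinol or its trifluoroacetate. The fallback sets out from 11 and does not depend on a benzylic cation. Wolff–Kishner reduction in the Huang-Minlon manner (N2H4·H2O, KOH, diethylene glycol, 130 °C then 200 °C) passes through the hydrazone of the macrocyclic ketone F4 and loses N2 to give the methylene compound. It comes back to the route at 13. Any methyl ether lost in the hot alkali is harmless, because step 9 removes all three.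

**Further compounds**

F1 | step 7 | 1-[4-[3-(9-iodononyl)-5-methoxyphenoxy]-3,5-dimethoxyphenyl]prop-2-en-1-ol (racemic) | C=CC(O)c1cc(OC)c(Oc2cc(OC)cc(CCCCCCCCCI)c2)c(OC)c1
F2 | step 7 | 1-[4-[3-(9-iodononyl)-5-methoxyphenoxy]-3,5-dimethoxyphenyl]prop-2-en-1-one | C=CC(=O)c1cc(OC)c(Oc2cc(OC)cc(CCCCCCCCCI)c2)c(OC)c1
F3 | step 2 | [3-methoxy-5-(10-methoxy-10-oxodecyl)phenyl]boronic acid | COC(=O)CCCCCCCCCc1cc(OC)cc(B(O)O)c1
F4 | step 8 | hydrazone of 1^5,3^2,3^6-trimethoxy-2-oxa-1(1,3),3(1,4)-dibenzenacyclopentadecaphan-4-one | COc1cc2cc(c1)Oc1c(OC)cc(cc1OC)C(=NN)CCCCCCCCCCC2
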